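**Plan**

- Retrosynthesis cuts, in order: the chalcone Cα=Cβ bond (aldol) and the aryl–C(=O) bond (directed lithiation/acylation); the oxane C2–aryl and C2–H bonds (aryllithium addition to a δ-lactone, then hydride); the O1–C6 bond of the oxane, by taking out O1 (retro-Baeyer–Villiger) to reach a cyclopentanone; the ring–side-chain bond (Sonogashira) and the C4–aryl bond (cuprate).
- Feature used: in the oxane ring, O1 sits between C6 (a secondary, alkyl-substituted carbon) and C2 (which can be raised to a lactone carbonyl). Without O1, the carbons C2–C6 form a cyclopentanone on which the cis relation of the C4 aryl and the C6 chain is a cis-1,3 pattern on a five-membered carbocycle.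
- Forward: aryl cuprate plus (S)-4-acetoxycyclopentenone gives the (S)-4-arylcyclopentenone; α-iodination, Sonogashira coupling and hydrogenation give the cis-2,4-disubstituted cyclopentanone; ring expansion gives the δ-lactone; aryl addition and reduction give the oxane; acetylation, aldol condensation and MOM removal finish.
- Stereochemistry: C4 comes from the purchased (1R,4S)-monoacetate (anti cuprate addition; the relay centre is then erased). C6 is set by hydrogenation anti to the C4 aryl and kept by the retentive migration. C2 is set by axial hydride delivery to the oxocarbenium ion.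

Key step: step 8

Assumption: lithiation of 2 with n-BuLi is taken to occur at C4, between the two MOM ethers (the site with the strongest cooperative direction); compounds 3, 11 and 16 are taken as purchasable.

**Step 1**
Reactants: 1 5-methoxybenzene-1,3-diol
Product: 2 1-methoxy-3,5-bis(methoxymethoxy)benzene
Conditions: NaH, MOMCl, DMF, 0 °C → rt
Reagents that add atoms: chloromethyl methyl ether (MOMCl), COCCl
Why: O-alkylation of both phenoxides (Williamson-type MOM protection) should be clean, and the two MOM ethers later act as ortho-directing groups.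

**Step 2**
Reactants: 3 (1R,4S)-cis-4-acetoxycyclopent-2-en-1-ol
Product: 4 (S)-4-oxocyclopent-2-en-1-yl acetate
Conditions: activated MnO2, CH2Cl2, rt
Reagents that add atoms: none
Why: Allylic alcohol oxidation with MnO2 under neutral conditions should give the enone without touching the acetate or the stereocentre that carries it.

**Step 3**
Reactants: 2 1-methoxy-3,5-bis(methoxymethoxy)benzene; 4 (S)-4-oxocyclopent-2-en-1-yl acetate
Product: 9 (4S)-4-[4-methoxy-2,6-bis(methoxymethoxy)phenyl]cyclopent-2-en-1-one, via aryllithium 5 (not isolated), via diarylcuprate 6 (not isolated), via silyl enol ether 7 (not isolated), via acetoxy ketone 8 (not isolated)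
Conditions: 2 (2.2 equiv), n-BuLi, THF, 0 °C; CuI, −40 °C; TMSCl then 4, −78 °C; NH4Cl aq, citric acid aq; crude, Et3N, CH2Cl2, 0 °C
Reagents that add atoms: none
Why: Directed ortho-metalation between the two MOM ethers and TMSCl-assisted 1,4-addition of the Gilman cuprate anti to the neighbouring acetoxy group should set the aryl-bearing centre (R in 8), and E1cB loss of acetate with the weak base Et3N then moves the enone and erases the acetoxy centre without exposing the base-sensitive γ-aryl enone to a strong base.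

**Step 4**
Reactants: 9 (4S)-4-[4-methoxy-2,6-bis(methoxymethoxy)phenyl]cyclopent-2-en-1-one
Product: 10 (4S)-2-iodo-4-[4-methoxy-2,6-bis(methoxymethoxy)phenyl]cyclopent-2-en-1-one
Conditions: I2, pyridine, CH2Cl2, 0 °C → rt, dark
Reagents that add atoms: iodine, II
Why: Pyridine-mediated α-iodination of the enone (conjugate addition of pyridine, iodination of the enolate, E1cB loss of pyridine) should functionalise only the α-vinyl carbon and leave C4 untouched, because pyridine is too weak a base to remove the γ-hydrogen.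

**Step 5**
Reactants: 11 4-(methoxymethoxy)benzaldehyde
Product: 12 1-ethynyl-4-(methoxymethoxy)benzene
Conditions: dimethyl (1-diazo-2-oxopropyl)phosphonate, K2CO3, MeOH, rt
Reagents that add atoms: dimethyl (1-diazo-2-oxopropyl)phosphonate, CC(=O)C(=[N+]=[N-])P(=O)(OC)OC
Why: Ohira–Bestmann (Seyferth–Gilbert) homologation should convert the aromatic aldehyde into the terminal alkyne under mild basic conditions that MOM ethers tolerate.

**Step 6**
Reactants: 10 (4S)-2-iodo-4-[4-methoxy-2,6-bis(methoxymethoxy)phenyl]cyclopent-2-en-1-one; 12 1-ethynyl-4-(methoxymethoxy)benzene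
Product: 13 (4S)-4-[4-methoxy-2,6-bis(methoxymethoxy)phenyl]-2-{[4-(methoxymethoxy)phenyl]ethynyl}cyclopent-2-en-1-one
Conditions: Pd(PPh3)2Cl2 (cat.), CuI (cat.), Et3N, THF, 0 °C → rt
Reagents that add atoms: none
Why: Sonogashira coupling of the α-iodoenone (a reactive vinyl iodide) with the terminal arylalkyne should proceed under a mild amine base at low temperature, which keeps the C4 centre intact.

**Step 7**
Reactants: 13 (4S)-4-[4-methoxy-2,6-bis(methoxymethoxy)phenyl]-2-{[4-(methoxymethoxy)phenyl]ethynyl}cyclopent-2-en-1-one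
Product: 14 (2S,4R)-4-[4-methoxy-2,6-bis(methoxymethoxy)phenyl]-2-{2-[4-(methoxymethoxy)phenyl]ethyl}cyclopentan-1-one
Conditions: H2 (1 atm), 10% Pd/C, EtOAc, rt
Reagents that add atoms: none
Why: Heterogeneous hydrogenation should saturate the alkyne and the ring C=C, with hydrogen delivered to the ring alkene from the face opposite the bulky C4 aryl group, so that the new C2 centre is S and the chain is cis to the aryl.

**Step 8**
Reactants: 14 (2S,4R)-4-[4-methoxy-2,6-bis(methoxymethoxy)phenyl]-2-{2-[4-(methoxymethoxy)phenyl]ethyl}cyclopentan-1-one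
Product: 15 (4R,6S)-4-[4-methoxy-2,6-bis(methoxymethoxy)phenyl]-6-{2-[4-(methoxymethoxy)phenyl]ethyl}oxan-2-one
Conditions: mCPBA, NaHCO3, CH2Cl2, 0 °C → rt
Reagents that add atoms: 3-chloroperoxybenzoic acid (mCPBA), OOC(=O)c1cccc(Cl)c1
Why: The peracid adds to the C1 carbonyl to give the Criegee adduct, and the more substituted α-carbon C2 (secondary, bearing the arylethyl chain) shifts from C1 to the peroxide oxygen as 3-chlorobenzoate leaves, so one oxygen atom enters the C1–C2 bond and the five-membered carbocycle becomes the six-membered oxan-2-one. The closest known reaction type is the Baeyer–Villiger oxidation of 2-alkylcyclopentanones to 6-alkyl δ-valerolactones. The six-membered ring is not closed by a cyclisation but arises by ring enlargement through this 1,2-shift, so no exo or endo closure mode applies. No new stereocentre is formed: the migrating carbon keeps its configuration (concerted shift with retention), so the cis relation of chain and aryl in 14 becomes the cis relation of C6 and C4 in 15. The step needs regioselectivity (migration of C2, not of the C5 methylene) and chemoselectivity (ketone, not the electron-rich arene). The first is secured by the higher migratory aptitude of the secondary carbon, the second by buffered, acid-free conditions at low temperature, under which electrophilic hydroxylation of the arene should be slow.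

**Step 9**
Reactants: 15 (4R,6S)-4-[4-methoxy-2,6-bis(methoxymethoxy)phenyl]-6-{2-[4-(methoxymethoxy)phenyl]ethyl}oxan-2-one; 16 1-bromo-4-(methoxymethoxy)benzene
Product: 19 (2S,4R,6S)-4-[4-methoxy-2,6-bis(methoxymethoxy)phenyl]-2-[4-(methoxymethoxy)phenyl]-6-{2-[4-(methoxymethoxy)phenyl]ethyl}oxane, via aryllithium 17 (not isolated), via lactol 18 (not isolated)
Conditions: 16, n-BuLi, THF, −78 °C; then 15, −78 °C; NH4Cl aq; crude, Et3SiH, BF3·OEt2, CH2Cl2/MeCN, −78 → −40 °C
Reagents that add atoms: none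
Why: Single addition of the aryllithium to the δ-lactone at −78 °C should give the lactol, and reductive etherification (ionisation to the 2-aryl oxocarbenium ion, then axial hydride delivery from Et3SiH in the half-chair with the C4 and C6 groups equatorial) should set C2 as S with all three substituents cis.

**Step 10**
Reactants: 19 (2S,4R,6S)-4-[4-methoxy-2,6-bis(methoxymethoxy)phenyl]-2-[4-(methoxymethoxy)phenyl]-6-{2-[4-(methoxymethoxy)phenyl]ethyl}oxane
Product: 21 1-{6-methoxy-2,4-bis(methoxymethoxy)-3-[(2S,4R,6S)-2-[4-(methoxymethoxy)phenyl]-6-{2-[4-(methoxymethoxy)phenyl]ethyl}oxan-4-yl]phenyl}ethan-1-one, via aryllithium 20 (not isolated)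
Conditions: n-BuLi, THF, −20 → 0 °C; MeC(O)N(OMe)Me, −78 → 0 °C
Reagents that add atoms: N-methoxy-N-methylacetamide, CC(=O)N(C)OC
Why: Directed ortho-metalation should occur at the only ring position flanked by two oxygen groups (OMe and OMOM), and acylation of the aryllithium with the Weinreb amide stops at the methyl ketone.

**Step 11**
Reactants: 21 1-{6-methoxy-2,4-bis(methoxymethoxy)-3-[(2S,4R,6S)-2-[4-(methoxymethoxy)phenyl]-6-{2-[4-(methoxymethoxy)phenyl]ethyl}oxan-4-yl]phenyl}ethan-1-one; 11 4-(methoxymethoxy)benzaldehyde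
Product: 22 (E)-1-{6-methoxy-2,4-bis(methoxymethoxy)-3-[(2S,4R,6S)-2-[4-(methoxymethoxy)phenyl]-6-{2-[4-(methoxymethoxy)phenyl]ethyl}oxan-4-yl]phenyl}-3-[4-(methoxymethoxy)phenyl]prop-2-en-1-one
Conditions: KOH, EtOH/H2O, rt
Reagents that add atoms: none
Why: Claisen–Schmidt aldol condensation of the methyl ketone with the non-enolisable aromatic aldehyde should give the (E)-enone by E1cB dehydration under thermodynamic control, and ethers and acetals are stable to the base.

**Step 12**
Reactants: 22 (E)-1-{6-methoxy-2,4-bis(methoxymethoxy)-3-[(2S,4R,6S)-2-[4-(methoxymethoxy)phenyl]-6-{2-[4-(methoxymethoxy)phenyl]ethyl}oxan-4-yl]phenyl}-3-[4-(methoxymethoxy)phenyl]prop-2-en-1-one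
Product: 23 (E)-1-{2,4-dihydroxy-3-[(2S,4R,6S)-2-(4-hydroxyphenyl)-6-[2-(4-hydroxyphenyl)ethyl]oxan-4-yl]-6-methoxyphenyl}-3-(4-hydroxyphenyl)prop-2-en-1-one
Conditions: 3 M HCl, MeOH/THF, rt → 40 °C
Reagents that add atoms: none
Why: Acid-catalysed acetal exchange with methanol should remove all four MOM ethers under conditions mild enough for the chalcone, and the all-equatorial oxane is also the thermodynamic isomer should C2 ionise reversibly.

**Compound list**

1 | 5-methoxybenzene-1,3-diol | COc1cc(O)cc(O)c1 | starting material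
2 | 1-methoxy-3,5-bis(methoxymethoxy)benzene | COCOc1cc(OC)cc(OCOC)c1 | intermediate
3 | (1R,4S)-cis-4-acetoxycyclopent-2-en-1-ol | O[C@H]1C=C[C@@H](OC(C)=O)C1 | starting material
4 | (S)-4-oxocyclopent-2-en-1-yl acetate | O=C1C=C[C@@H](OC(C)=O)C1 | intermediate
5 | [4-methoxy-2,6-bis(methoxymethoxy)phenyl]lithium | [Li]c1c(OCOC)cc(OC)cc1OCOC | intermediate
6 | lithium bis[4-methoxy-2,6-bis(methoxymethoxy)phenyl]cuprate | [Li+].COCOc1cc(OC)cc(OCOC)c1[Cu-]c1c(OCOC)cc(OC)cc1OCOC | intermediate
7 | (1S,2R)-2-[4-methoxy-2,6-bis(methoxymethoxy)phenyl]-4-(trimethylsilyloxy)cyclopent-3-en-1-yl acetate | C[Si](C)(C)OC1=C[C@H](c2c(OCOC)cc(OC)cc2OCOC)[C@@H](OC(C)=O)C1 | intermediate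
8 | (1S,2R)-2-[4-methoxy-2,6-bis(methoxymethoxy)phenyl]-4-oxocyclopentyl acetate | O=C1C[C@H](c2c(OCOC)cc(OC)cc2OCOC)[C@@H](OC(C)=O)C1 | intermediate
9 | (4S)-4-[4-methoxy-2,6-bis(methoxymethoxy)phenyl]cyclopent-2-en-1-one | O=C1C=C[C@@H](c2c(OCOC)cc(OC)cc2OCOC)C1 | intermediate
10 | (4S)-2-iodo-4-[4-methoxy-2,6-bis(methoxymethoxy)phenyl]cyclopent-2-en-1-one | O=C1C(I)=C[C@@H](c2c(OCOC)cc(OC)cc2OCOC)C1 | intermediate
11 | 4-(methoxymethoxy)benzaldehyde | O=Cc1ccc(OCOC)cc1 | starting material
12 | 1-ethynyl-4-(methoxymethoxy)benzene | C#Cc1ccc(OCOC)cc1 | intermediate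
13 | (4S)-4-[4-methoxy-2,6-bis(methoxymethoxy)phenyl]-2-{[4-(methoxymethoxy)phenyl]ethynyl}cyclopent-2-en-1-one | O=C1C(C#Cc2ccc(OCOC)cc2)=C[C@@H](c2c(OCOC)cc(OC)cc2OCOC)C1 | intermediate
14 | (2S,4R)-4-[4-methoxy-2,6-bis(methoxymethoxy)phenyl]-2-{2-[4-(methoxymethoxy)phenyl]ethyl}cyclopentan-1-one | O=C1[C@@H](CCc2ccc(OCOC)cc2)C[C@@H](c2c(OCOC)cc(OC)cc2OCOC)C1 | intermediate
15 | (4R,6S)-4-[4-methoxy-2,6-bis(methoxymethoxy)phenyl]-6-{2-[4-(methoxymethoxy)phenyl]ethyl}oxan-2-one | O=C1C[C@H](c2c(OCOC)cc(OC)cc2OCOC)C[C@H](CCc2ccc(OCOC)cc2)O1 | intermediate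
16 | 1-bromo-4-(methoxymethoxy)benzene | COCOc1ccc(Br)cc1 | starting material
17 | [4-(methoxymethoxy)phenyl]lithium | [Li]c1ccc(OCOC)cc1 | intermediate
18 | (4R,6S)-4-[4-methoxy-2,6-bis(methoxymethoxy)phenyl]-2-[4-(methoxymethoxy)phenyl]-6-{2-[4-(methoxymethoxy)phenyl]ethyl}oxan-2-ol (anomer mixture, in equilibrium with the open hydroxy ketone) | OC1(c2ccc(OCOC)cc2)C[C@H](c2c(OCOC)cc(OC)cc2OCOC)C[C@H](CCc2ccc(OCOC)cc2)O1 | intermediate
19 | (2S,4R,6S)-4-[4-methoxy-2,6-bis(methoxymethoxy)phenyl]-2-[4-(methoxymethoxy)phenyl]-6-{2-[4-(methoxymethoxy)phenyl]ethyl}oxane | COc1cc(OCOC)c([C@@H]2C[C@H](CCc3ccc(OCOC)cc3)O[C@H](c3ccc(OCOC)cc3)C2)c(OCOC)c1 | intermediate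
20 | 3-lithio derivative of 19 (lithium on the trioxygenated ring between OMe and OMOM) | COc1cc(OCOC)c([C@@H]2C[C@H](CCc3ccc(OCOC)cc3)O[C@H](c3ccc(OCOC)cc3)C2)c(OCOC)c1[Li] | intermediate
21 | 1-{6-methoxy-2,4-bis(methoxymethoxy)-3-[(2S,4R,6S)-2-[4-(methoxymethoxy)phenyl]-6-{2-[4-(methoxymethoxy)phenyl]ethyl}oxan-4-yl]phenyl}ethan-1-one | COc1cc(OCOC)c([C@@H]2C[C@H](CCc3ccc(OCOC)cc3)O[C@H](c3ccc(OCOC)cc3)C2)c(OCOC)c1C(C)=O | intermediate
22 | (E)-1-{6-methoxy-2,4-bis(methoxymethoxy)-3-[(2S,4R,6S)-2-[4-(methoxymethoxy)phenyl]-6-{2-[4-(methoxymethoxy)phenyl]ethyl}oxan-4-yl]phenyl}-3-[4-(methoxymethoxy)phenyl]prop-2-en-1-one | COc1cc(OCOC)c([C@@H]2C[C@H](CCc3ccc(OCOC)cc3)O[C@H](c3ccc(OCOC)cc3)C2)c(OCOC)c1C(=O)/C=C/c1ccc(OCOC)cc1 | intermediate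
23 | (E)-1-{2,4-dihydroxy-3-[(2S,4R,6S)-2-(4-hydroxyphenyl)-6-[2-(4-hydroxyphenyl)ethyl]oxan-4-yl]-6-methoxyphenyl}-3-(4-hydroxyphenyl)prop-2-en-1-one | COc1cc(O)c([C@@H]2C[C@H](CCc3ccc(O)cc3)O[C@H](c3ccc(O)cc3)C2)c(O)c1C(=O)/C=C/c1ccc(O)cc1 | target

**Totals**

Total step count: 12. Longest linear sequence: 10 steps (steps 1, 3, 4, 6, 7, 8, 9, 10, 11, 12 from 1; the same length from 3 through step 2).

**Steps most likely to fail**

1. Step 8. The peracid may hydroxylate the very electron-rich trioxygenated ring faster than it oxidises the slowly reacting cyclopentanone, and some migration of the methylene carbon may erode regiocontrol. The fallback sets out from 14 and comes back at 15 without any peracid. Ketone 14 is converted (TMSCl, NaI, Et3N, MeCN) into the more substituted silyl enol ether {[(4R)-4-[4-methoxy-2,6-bis(methoxymethoxy)phenyl]-2-{2-[4-(methoxymethoxy)phenyl]ethyl}cyclopent-1-en-1-yl]oxy}trimethylsilane F1. Catalytic OsO4 with NMO, which does not attack the arene, turns it into the α-hydroxy ketone (2R,4R)-2-hydroxy-4-[4-methoxy-2,6-bis(methoxymethoxy)phenyl]-2-{2-[4-(methoxymethoxy)phenyl]ethyl}cyclopentan-1-one F2. Cleavage with NaIO4 in aqueous THF gives the δ-keto acid (3R)-3-[4-methoxy-2,6-bis(methoxymethoxy)phenyl]-7-[4-(methoxymethoxy)phenyl]-5-oxoheptanoic acid F3. Cyclodehydration (Ac2O, NaOAc) gives the enol lactone (4S)-4-[4-methoxy-2,6-bis(methoxymethoxy)phenyl]-6-{2-[4-(methoxymethoxy)phenyl]ethyl}-3,4-dihydro-2H-pyran-2-one F4. Hydrogenation (H2, Pd/C) from the face opposite the C4 aryl group should then give the cis lactone 15.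

2. Step 4. Iodine may also substitute the free positions of the electron-rich aryl ring, and prolonged contact with base may erode the configuration at C4 through γ-deprotonation of the enone. The fallback sets out from 9 (with alkyne 12) and comes back at 14, avoiding electrophilic halogen. Hydroboration of 12 with disiamylborane and oxidation (NaBO3) gives 2-[4-(methoxymethoxy)phenyl]acetaldehyde F5. Conjugate reduction of 9 with [(Ph3P)CuH]6 in THF generates the C2 enolate regiospecifically, and trapping with F5 gives the aldol (4R)-2-{1-hydroxy-2-[4-(methoxymethoxy)phenyl]ethyl}-4-[4-methoxy-2,6-bis(methoxymethoxy)phenyl]cyclopentan-1-one F6 as a diastereomer mixture. MsCl and Et3N give the mesylate 1-{(4R)-4-[4-methoxy-2,6-bis(methoxymethoxy)phenyl]-2-oxocyclopentyl}-2-[4-(methoxymethoxy)phenyl]ethyl methanesulfonate F7. DBU eliminates it to the exocyclic enone (2E,4R)-4-[4-methoxy-2,6-bis(methoxymethoxy)phenyl]-2-{2-[4-(methoxymethoxy)phenyl]ethylidene}cyclopentan-1-one F8, in which C4 is no longer acidic. Hydrogenation (H2, Pd/C) anti to the aryl group should then give 14.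

3. Step 10. Deprotonation may lose site selectivity (lithiation ortho to a single MOM ether on one of the other two rings, or at the benzylic C2–H of the oxane), or may stall on the crowded ring. The fallback sets out from 19 and comes back at 21 by fixing the site with a halogen first. NBS (1 equiv, MeCN, −40 °C) should brominate only the most electron-rich ring to give (2S,4R,6S)-4-[3-bromo-4-methoxy-2,6-bis(methoxymethoxy)phenyl]-2-[4-(methoxymethoxy)phenyl]-6-{2-[4-(methoxymethoxy)phenyl]ethyl}oxane F9. Bromine–lithium exchange (t-BuLi, THF, −78 °C) and quenching with N-methoxy-N-methylacetamide then give 21.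

**Further compounds**

F1 | step 8 | {[(4R)-4-[4-methoxy-2,6-bis(methoxymethoxy)phenyl]-2-{2-[4-(methoxymethoxy)phenyl]ethyl}cyclopent-1-en-1-yl]oxy}trimethylsilane | C[Si](C)(C)OC1=C(CCc2ccc(OCOC)cc2)C[C@@H](c2c(OCOC)cc(OC)cc2OCOC)C1
F2 | step 8 | (2R,4R)-2-hydroxy-4-[4-methoxy-2,6-bis(methoxymethoxy)phenyl]-2-{2-[4-(methoxymethoxy)phenyl]ethyl}cyclopentan-1-one | O=C1[C@@](O)(CCc2ccc(OCOC)cc2)C[C@@H](c2c(OCOC)cc(OC)cc2OCOC)C1
F3 | step 8 | (3R)-3-[4-methoxy-2,6-bis(methoxymethoxy)phenyl]-7-[4-(methoxymethoxy)phenyl]-5-oxoheptanoic acid | OC(=O)C[C@H](c1c(OCOC)cc(OC)cc1OCOC)CC(=O)CCc1ccc(OCOC)cc1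
F4 | step 8 | (4S)-4-[4-methoxy-2,6-bis(methoxymethoxy)phenyl]-6-{2-[4-(methoxymethoxy)phenyl]ethyl}-3,4-dihydro-2H-pyran-2-one | O=C1C[C@H](c2c(OCOC)cc(OC)cc2OCOC)C=C(CCc2ccc(OCOC)cc2)O1
F5 | step 4 | 2-[4-(methoxymethoxy)phenyl]acetaldehyde | O=CCc1ccc(OCOC)cc1
F6 | step 4 | (4R)-2-{1-hydroxy-2-[4-(methoxymethoxy)phenyl]ethyl}-4-[4-methoxy-2,6-bis(methoxymethoxy)phenyl]cyclopentan-1-one (diastereomer mixture at C2 and the carbinol carbon) | O=C1C(C(O)Cc2ccc(OCOC)cc2)C[C@@H](c2c(OCOC)cc(OC)cc2OCOC)C1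
F7 | step 4 | 1-{(4R)-4-[4-methoxy-2,6-bis(methoxymethoxy)phenyl]-2-oxocyclopentyl}-2-[4-(methoxymethoxy)phenyl]ethyl methanesulfonate | O=C1C(C(OS(C)(=O)=O)Cc2ccc(OCOC)cc2)C[C@@H](c2c(OCOC)cc(OC)cc2OCOC)C1
F8 | step 4 | (2E,4R)-4-[4-methoxy-2,6-bis(methoxymethoxy)phenyl]-2-{2-[4-(methoxymethoxy)phenyl]ethylidene}cyclopentan-1-one | O=C1/C(=C/Cc2ccc(OCOC)cc2)C[C@@H](c2c(OCOC)cc(OC)cc2OCOC)C1
F9 | step 10 | (2S,4R,6S)-4-[3-bromo-4-methoxy-2,6-bis(methoxymethoxy)phenyl]-2-[4-(methoxymethoxy)phenyl]-6-{2-[4-(methoxymethoxy)phenyl]ethyl}oxane | COc1cc(OCOC)c([C@@H]2C[C@H](CCc3ccc(OCOC)cc3)O[C@H](c3ccc(OCOC)cc3)C2)c(OCOC)c1Br
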